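## The problem

The target is a daucane: a cyclopentane (ring A: C1–C2–C3–C4–C5) trans-fused through C1–C5 to a cycloheptane (ring B: C1, C5, C6, C7, C8, C9, C10). C1 carries the angular methyl group, C4 an isopropyl carbinol and C8 a methyl group; β is the face of the C1 methyl group and α the face of H-5. Eight stereocentres must be set: C1 (methyl β), C2 (acetate α), C4 (OH β, isopropyl α), C5 (H α), C6 (3,4-dimethoxybenzoate α), C8 and C9 (oxirane) and C10 (OH α). C4 is the one centre that can be made enantioselectively in an open-chain precursor, and it can rule the others: it is vicinal to C5, two bonds from C1, and its hydroxyl is 1,3 to both C2 and C6, so hydride can be delivered from it to either carbon. The axial C1 methyl group in turn shields the β face of ring B. The sensitive parts are the two different esters beside a free C10 hydroxyl that is 1,3 to the acetate (acyl shift under base), the tertiary hydroxyl, which is β to a carbonyl whenever C2 or C6 is a ketone (retro-aldol, elimination), and above all the oxirane. As drawn, the oxirane is trans-fused to ring B (C8–O β, C9–O α): neither epoxidation of a ground-state cycloheptene nor an SN2 closure inside the ring can give it, and it will be strained and acid-labile, so it must come last. The feature that allows a short construction is that C5–C10 carry the substitution pattern of a benzene ring (oxygen at C6 ortho and methyl at C8 para to C5), while the seventh ring atom, C1, is a quaternary methyl-bearing carbon next to the C2 oxygen. Ring B is therefore an arene plus one carbenoid carbon, and ring A is the tether that delivers it.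

## Retrosynthesis

**Oxirane and C10 carbinol (25 ⇒ 24 ⇒ 22).** The last bonds made are C10–H and the two C–O bonds of the oxirane. Because the oxirane is trans-fused, the only ring-intact precursor is an (E)-configured C8=C9 bond, and the practical way to such a bond in a seven-membered ring is Z→E photoisomerisation of a cyclohept-2-enone. C10 is therefore taken back to a ketone: 25 comes from epoxy ketone 24 by chelation-controlled reduction, and 24 from enone 22 through its transient (E)-isomer 23. Cutting the oxirane last keeps the strained ring out of every other step; the price is that oxygen transfer to 23 has no direct precedent. Enone 22 has five stereocentres and no strain. The forward steps must intercept 23 before it relaxes, on the twist isomer that places C8–O on the β face, and then bring hydride to the β face of C10.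

**Ester and oxidation levels in ring B (22 ⇒ 20 + 21 ⇒ 19 ⇒ 18).** The C6–O acyl bond is cut, then C10 is returned to an alcohol and C6 to a ketone. Acylating C6 only after C10 has been oxidised avoids telling two secondary hydroxyls apart by acylation: in triol 19 an allylic-selective oxidant takes C10–OH, and in 20 the C6–OH is the only acylable hydroxyl, which acid chloride 21 then esterifies. The C6 carbinol of 19 is traced to ketone 18 because the β-hydroxyl at C4 can deliver hydride to the β face of C6. What is asked is site selectivity in the oxidation and facial selectivity in the reduction.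

**C10 oxygen (18 ⇒ 17 ⇒ 16).** The C10–O and C7–H bonds of 18 are cut together: γ,δ-epoxy enone 17 gives 18 on two-electron reduction, and 17 comes from dienone 16 by epoxidation of the remote double bond. This is preferred to a singlet-oxygen endoperoxide, which leaves an extra oxygen at C7, and to allylic oxidation of a monoene, where C7 and C10 would compete. The precursor 16 is a plain 2,4-cycloheptadienone. The peracid must take the γ,δ- and not the α,β-bond, and the reduction must break C9–O and protonate C7.

**C2 acetate (16 ⇒ 15 ⇒ 14).** The acetate is cut to the C2 alcohol and that to the C2 ketone of 14. This is done before C10 bears a hydroxyl: in 14 the C4–OH is the only hydroxyl β to C2, and hydride delivered from it gives the 2α-alcohol, whereas a C10–OH would direct to the other face. The forward reduction must take the saturated C2 ketone and spare the dienone carbonyl.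

**Unmasking (14 ⇒ 13).** Both Si–O bonds of a di-tert-butylsilylene that joins O4 to the enol oxygen at C6 are cut. This takes the β-hydroxy dione 14, with its retro-aldol liability and its C5 stereocentre, back to triene 13, which has only C1 and C4 as stereocentres. A silyl enol ether is chosen over a methyl enol ether because fluoride releases it without the strong acid that could rearomatise the norcaradiene form. C5 must settle trans-fused when the ketone is released.

**Key cut (13 ⇒ 11).** C1–C5 and C1–C10 are cut, by way of norcaradiene 12. Both rings and the quaternary centre disappear at once, leaving diazoketone 11, a benzene ring with one stereocentre. Cuts that close ring B by a single C–C bond (an aldol at C5–C6, or expansion of a six-membered ring) would each need a fully substituted ring A beforehand. The carbenoid must add to the C5–C10 bond and not to C5–C6, and on the face opposite the isopropyl group. The silylene ring is designed to enforce both, since it pins the C4–O bond in the arene plane and makes C5–C6 part of a ring.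

**Side chain (11 ⇒ 9 ⇒ 7 ⇒ 6).** The C1–C2 bond is cut (acylation of a diazoalkane by acid chloride 10 made from acid 9). The carboxyl carbon of 9 is the internal alkene carbon of the allyl group of 7 (oxidative cleavage through aldehyde 8), and the silylene of 7 is cut to phenol-diol 6. These are functional-group changes on one stereocentre; they only have to leave the silylene and the arene untouched.

**Carbinol and arene (6 ⇒ 4 ⇒ 1 + 2).** The C3–C4 bond is cut by enantioselective allylation of ketone 4, with the ortho-phenol as the handle that binds the chiral allylsilane. This class of reagent is chosen over catalytic allylboration because the ketone is branched and ortho-substituted. The aryl–acyl bond is cut by a Fries rearrangement of ester 3, made from 1 and 2. The allylation must add to the Re face; the Fries step must go ortho to oxygen and para to methyl.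

## Roads not taken

**Alternative 1:** ring B closed around a preformed (E)-alkene oxide. The cut is C5–C6: divalent samarium reduces a C5 bromide next to a C4 ketone and the samarium enolate adds to a C6 aldehyde, giving epoxy hydroazulenone A1 (C6–OH, C4 ketone, C2 and C10 silyl ethers, isopropyl and esters still to come).
- Merits: the trans-fused oxirane is made on an open chain from an (E)-trisubstituted alkene by ordinary, even reagent-controlled, epoxidation. In this respect the road is better than the chosen one, whose oxirane step is without precedent.
- Weak points: the Reformatsky closure forms a seven-membered ring beside the quaternary C1 and must pay the strain of the trans-fused oxabicyclo[5.1.0]octane in its transition state, while setting C5 and C6 together. The isopropyl group must then be added to the C4 ketone of A1, a β-hydroxy ketone with an enolisable C5, on the correct face. The strained oxirane is carried through that addition, two deprotections and two acylations. The chain with its four stereocentres is built linearly.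
- Comparison: the chosen plan answers with two rings and the quaternary centre from a benzene ring in one step, a bicyclic core in six steps, and an oxirane that exists only in the last two steps.

**Alternative 2:** conjugate methylation and aldol on a silyloxycyclopentenone. The cut is C1–CH3 and C5–C6 with no ring closed: a methyl cuprate, activated by a boron Lewis acid, adds to C1, and the enolate, passed to zinc, adds to an unsaturated aldehyde, giving ring-A aldol A2 (C4 ketone, C1 methyl and dithianyl, C5 bearing the C6 carbinol and a methallyl arm).
- Merits: C1 and C5 are set kinetically and trans in one operation on a five-membered ring, and the C2 oxygen is in place from the start. This is better than the chosen plan's reliance on equilibration at C5.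
- Weak points: A2 contains no ring B. C9 is still missing, a seven-membered closure between the dithiane carbon and the methallyl arm remains, and the oxirane then has to be fused trans onto a closed ring, exactly the problem of the chosen plan, or the ring closed around it. Conjugate addition to a β-dithianyl enone to make a quaternary centre is demanding, and the C4 carbinol still has to be made from the ketone.
- Comparison: the chosen plan has weaker control at C5 but far fewer steps to the bicycle.

**Alternative 3:** a hydrindanone expanded by one carbon through a siloxycyclopropane. Zinc-carbenoid cyclopropanation of the C10–C8 silyl enol ether, oxidative opening by a ferric salt and elimination form C9–C10 and C8–C9 and cleave the old C8–C10 bond, giving the fully acylated C10 enone A3, which is the same compound as 22.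
- Merits: all stereocentres of ring A, C5 and C6 are set on a rigid hydrindane by well-understood six-membered-ring chemistry, probably with better control than the chosen plan has at C5, and the expansion type is well known.
- Weak points: the hydrindanone with the tertiary carbinol and both esters must be built first, which is a long linear task. The tetrasubstituted silyl enol ether beside the quaternary C1 is hindered, and the Lewis-acidic oxidant meets a tertiary alcohol and two esters.
- Comparison: this road ends at 22 and therefore faces the same unprecedented oxirane step, so it gains nothing where the risk is highest. The chosen plan reaches 22 in fourteen steps from a cresol.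

Key step: step 6

Assumption: the oxirane is built exactly as drawn, trans-fused to ring B (C8–O β, C9–O α); the cis-fused isomer is treated as a different compound.
Assumption: in step 2 the (R,R) antipode of the allylsilane is taken to be the one that adds allyl to the Re face of 4; if the sense proves opposite, the (S,S) reagent is used and nothing else changes.

## Steps

Step 1
Reactants: 1 3-methylphenol; 2 2-methylpropanoyl chloride
Product: 4 1-(2-hydroxy-4-methylphenyl)-2-methylpropan-1-one, via 3-methylphenyl 2-methylpropanoate 3 (not isolated)
Conditions: neat, 80 °C; then AlCl3 (1.3 equiv), 140 °C; aq. HCl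
Reagents that add atoms: none
Why: O-Acylation followed by AlCl3-mediated Fries rearrangement; at 140 °C the ortho-hydroxy ketone is favoured as its aluminium chelate, and of the two ortho positions only the one para to the methyl group is unhindered.

Step 2
Reactants: 4 1-(2-hydroxy-4-methylphenyl)-2-methylpropan-1-one
Product: 6 2-[(3S)-3-hydroxy-2-methylhex-5-en-3-yl]-5-methylphenol, via spirocyclic silicon alkoxide 5 (not isolated)
Conditions: (R,R)-allylchlorosilane reagent (1.5 equiv), CH2Cl2, 23 → 40 °C; then 1 M aq. HCl, 0 °C, brief
Reagents that add atoms: (R,R)-2-allyl-1,3-bis(4-bromobenzyl)-2-chlorooctahydro-1H-1,3,2-benzodiazasilole, C=CC[Si]1(Cl)N(Cc2ccc(Br)cc2)[C@@H]2CCCC[C@H]2N1Cc1ccc(Br)cc1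
Why: Phenol-directed enantioselective allylation of a ketone by a strained chiral allylchlorosilane: the phenol displaces chloride, the silicon becomes Lewis acidic, binds the carbonyl oxygen and passes allyl to carbon through a closed six-membered transition state, which is why branched and ortho-substituted aryl ketones are tolerated. Allyl must add to the Re face to give the (S)-carbinol (C4 of the target), and the reagent antipode is chosen accordingly.

Step 3
Reactants: 6 2-[(3S)-3-hydroxy-2-methylhex-5-en-3-yl]-5-methylphenol
Product: 7 (4S)-2,2-di-tert-butyl-7-methyl-4-(propan-2-yl)-4-(prop-2-en-1-yl)-4H-1,3,2-benzodioxasiline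
Conditions: tBu2Si(OTf)2, 2,6-lutidine, CH2Cl2, 0 °C → rt
Reagents that add atoms: di-tert-butylsilyl bis(trifluoromethanesulfonate), CC(C)(C)[Si](OS(=O)(=O)C(F)(F)F)(OS(=O)(=O)C(F)(F)F)C(C)(C)C
Why: Silylene formation across a phenol and a 1,3-related tertiary alcohol; the second Si–O bond forms intramolecularly, so the hindered carbinol reacts. The ring protects both oxygens in one step, pins the C4–O bond in the arene plane for step 6 and makes the later C6 oxygen a fluoride-labile enol silyl ether.

Step 4
Reactants: 7 (4S)-2,2-di-tert-butyl-7-methyl-4-(propan-2-yl)-4-(prop-2-en-1-yl)-4H-1,3,2-benzodioxasiline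
Product: 9 [(4S)-2,2-di-tert-butyl-7-methyl-4-(propan-2-yl)-4H-1,3,2-benzodioxasilin-4-yl]acetic acid, via aldehyde 8 (not isolated)
Conditions: O3, MeCN/H2O 9:1, 0 °C; then NaClO2, NaH2PO4, 0 °C → rt
Reagents that add atoms: ozone, [O-][O+]=O; sodium chlorite, [Na+].[O-]Cl=O
Why: Ozonolysis in aqueous MeCN gives the aldehyde directly (water intercepts the carbonyl oxide) and Pinnick oxidation in the same flask gives the acid; the H2O2 formed in the first stage consumes HOCl, so the electron-rich ring is not chlorinated. The terminal alkene is far more reactive towards ozone than the arene, and the silylene is inert to both stages.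

Step 5
Reactants: 9 [(4S)-2,2-di-tert-butyl-7-methyl-4-(propan-2-yl)-4H-1,3,2-benzodioxasilin-4-yl]acetic acid
Product: 11 3-diazo-1-[(4S)-2,2-di-tert-butyl-7-methyl-4-(propan-2-yl)-4H-1,3,2-benzodioxasilin-4-yl]butan-2-one, via acid chloride 10 (not isolated)
Conditions: 1-chloro-N,N,2-trimethylprop-1-en-1-amine, CH2Cl2, 0 °C; then CH3CHN2 (3 equiv), Et2O, −20 → 0 °C
Reagents that add atoms: diazoethane, CC=[N+]=[N-]
Why: The α-chloroenamine makes the acid chloride without releasing HCl, and acylation of diazoethane (the first stage of an Arndt–Eistert sequence) gives the α-methyl diazoketone; a second equivalent of diazoethane removes HCl as chloroethane.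

Step 6
Reactants: 11 3-diazo-1-[(4S)-2,2-di-tert-butyl-7-methyl-4-(propan-2-yl)-4H-1,3,2-benzodioxasilin-4-yl]butan-2-one
Product: 13 (1S,4S)-4,6-[(di-tert-butylsilanediyl)bis(oxy)]dauca-5,7,9-trien-2-one, via norcaradiene 12 (not isolated)
Conditions: Rh2(O2CC3F7)4 (1 mol %), CH2Cl2, rt, slow addition of 11
Reagents that add atoms: none
Why: Rh2(O2CC3F7)4 expels N2 from 11 to give an electrophilic rhodium carbenoid at C1, which adds across the C5–C10 π-bond of the electron-rich arene to give norcaradiene 12; 12 opens by disrotatory six-electron electrocyclic cleavage of the C5–C10 σ-bond to cycloheptatriene 13. The closest known reaction type is the intramolecular Büchner reaction of 1-diazo-4-arylbutan-2-ones and their α-methyl homologues to 3,4-dihydroazulen-1(2H)-ones. Ring A closes by carbenoid addition through the three-atom tether C2–C3–C4 (C1–C5 formed in a 5-exo sense, cyclopropane cis-fused to the new five-membered ring). Ring B is not closed from a chain but arises from the benzene ring when C1 is inserted between C5 and C10 (C1–C10 formed, then ring opening). The one new stereocentre, C1, is controlled by C4: the dioxasiline ring holds the C4–O bond in the arene plane, so C3 and the isopropyl group project to opposite faces, the carbenoid can only reach the face that carries C3, and the C1 methyl group ends cis to the C4 oxygen and trans to isopropyl. Site selectivity for C5–C10 over C5–C6 is needed and is secured by the same ring, because the C5–C6 bond is part of the dioxasiline and bears the bulky silicon. Selectivity for arene addition over 1,5-insertion into the isopropyl methine C–H is needed and is sought with the perfluorobutyrate ligands, which make the carbenoid most electrophilic. The α-methyl group has only primary hydrogens, so 1,2-hydride shift is slow, and both oxygens are silylated, so no O–H insertion can occur.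

Step 7
Reactants: 13 (1S,4S)-4,6-[(di-tert-butylsilanediyl)bis(oxy)]dauca-5,7,9-trien-2-one
Product: 14 4β-hydroxy-5αH-dauca-7,9-diene-2,6-dione
Conditions: HF·pyridine, pyridine/THF, 0 °C → rt
Reagents that add atoms: none
Why: Fluoride cleaves the enol Si–O bond and then the tertiary Si–O bond; the dienol tautomerises to the C6 ketone by protonation at C5 and the C4 hydroxyl is freed, without the strong Brønsted acid that would invite norcaradiene-to-tetralone rearomatisation. C5 is epimerisable here and should settle trans-fused (H-5 α), the arrangement that keeps the C4 isopropyl group cis to H-5 and not to the C5–C6 bond.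

Step 8
Reactants: 14 4β-hydroxy-5αH-dauca-7,9-diene-2,6-dione
Product: 15 2α,4β-dihydroxy-5αH-dauca-7,9-dien-6-one
Conditions: Me4NBH(OAc)3 (1.5 equiv), MeCN/AcOH 1:1, −40 °C
Reagents that add atoms: none
Why: Evans–Saksena reduction: the C4 hydroxyl exchanges onto boron and hands hydride to the β face of C2, giving the 2α-alcohol (trans-1,3-diol); no other hydroxyl is present to direct to the α face. The conjugated C6 carbonyl is less electrophilic and is spared by limiting the reagent at low temperature.

Step 9
Reactants: 15 2α,4β-dihydroxy-5αH-dauca-7,9-dien-6-one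
Product: 16 2α-acetoxy-4β-hydroxy-5αH-dauca-7,9-dien-6-one
Conditions: Ac2O, pyridine, DMAP (cat.), CH2Cl2, rt
Reagents that add atoms: acetic anhydride, CC(=O)OC(C)=O
Why: Acylation of the only secondary hydroxyl; the tertiary C4 hydroxyl does not react under these conditions.

Step 10
Reactants: 16 2α-acetoxy-4β-hydroxy-5αH-dauca-7,9-dien-6-one
Product: 17 2α-acetoxy-9α,10α-epoxy-4β-hydroxy-5αH-dauc-7-en-6-one
Conditions: mCPBA, NaHCO3, CH2Cl2, 0 °C
Reagents that add atoms: 3-chloroperoxybenzoic acid (mCPBA), OOC(=O)c1cccc(Cl)c1
Why: Peracids epoxidise 2,4-dienones at the γ,δ-double bond because the α,β-bond is the more deactivated; attack anti to the axial C1 methyl group gives the 9α,10α-oxirane. The configuration at C10 is erased in step 13 but is needed in the fallback to step 15.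

Step 11
Reactants: 17 2α-acetoxy-9α,10α-epoxy-4β-hydroxy-5αH-dauc-7-en-6-one
Product: 18 2α-acetoxy-4β,10α-dihydroxy-5αH-dauc-8-en-6-one
Conditions: SmI2 (2.2 equiv), THF/MeOH, −78 °C
Reagents that add atoms: none
Why: SmI2 reduction of a γ,δ-epoxy enone: electron transfer to the enone cleaves the allylic C9–O bond, and the samarium dienolate is protonated by MeOH at C7, giving the β,γ-enone with the oxygen left on C10. The ester and the tertiary alcohol are inert at −78 °C.

Step 12
Reactants: 18 2α-acetoxy-4β,10α-dihydroxy-5αH-dauc-8-en-6-one
Product: 19 2α-acetoxy-5αH-dauc-8-ene-4β,6α,10α-triol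
Conditions: Me4NBH(OAc)3, MeCN/AcOH 1:1, −20 °C
Reagents that add atoms: none
Why: Second Evans–Saksena reduction: the C4 hydroxyl, the only hydroxyl β to the ketone, delivers hydride to the β face of C6 and sets the 6α-alcohol; the C10 hydroxyl is too remote to compete and C2 is already an ester.

Step 13
Reactants: 19 2α-acetoxy-5αH-dauc-8-ene-4β,6α,10α-triol
Product: 20 2α-acetoxy-4β,6α-dihydroxy-5αH-dauc-8-en-10-one
Conditions: MnO2, CH2Cl2, rt
Reagents that add atoms: none
Why: MnO2 oxidises allylic alcohols only, so the C10 hydroxyl becomes the enone carbonyl while the homoallylic C6 hydroxyl and the tertiary one stay; the two secondary alcohols are thus told apart without a protecting group.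

Step 14
Reactants: 20 2α-acetoxy-4β,6α-dihydroxy-5αH-dauc-8-en-10-one; 21 3,4-dimethoxybenzoyl chloride
Product: 22 2α-acetoxy-6α-(3,4-dimethoxybenzoyloxy)-4β-hydroxy-5αH-dauc-8-en-10-one
Conditions: Et3N, DMAP, CH2Cl2, 0 °C → rt
Reagents that add atoms: none
Why: DMAP-catalysed acylation of the one remaining secondary hydroxyl by the acid chloride; base is kept mild and cold to avoid vinylogous elimination of the new ester through C7.

Step 15
Reactants: 22 2α-acetoxy-6α-(3,4-dimethoxybenzoyloxy)-4β-hydroxy-5αH-dauc-8-en-10-one
Product: 24 2α-acetoxy-6α-(3,4-dimethoxybenzoyloxy)-8β,9α-epoxy-4β-hydroxy-5αH-daucan-10-one, via (8E)-enone 23 (not isolated)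
Conditions: hν (366 nm), CH2Cl2, −78 °C; then DMDO (acetone), dark, −78 → −40 °C
Reagents that add atoms: dimethyldioxirane (DMDO), CC1(C)OO1
Why: Proposed new method: irradiation into the n→π* band at 366 nm, where the dimethoxybenzoate does not absorb, converts the cyclohept-2-enone 22 into its (E)-isomer 23, as cyclohept-2-enones are known to do at low temperature; the twisted C8=C9 bond of 23 is no longer conjugated, is raised in energy like a trans-cycloalkene, and should accept oxygen from the neutral electrophile DMDO in a concerted, stereoretentive transfer on its one exposed face, so that the E geometry becomes the trans-fused oxirane (C8–O β, C9–O α when the twist carries C7 to the β face and C10 to the α face); the closest known reaction types are the trapping of photogenerated (E)-cyclohept-2-enones by dienes and nucleophiles and the stereoretentive dioxirane epoxidation of trans-cyclooctenes, and unconsumed 22 is recycled.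

Step 16
Reactants: 24 2α-acetoxy-6α-(3,4-dimethoxybenzoyloxy)-8β,9α-epoxy-4β-hydroxy-5αH-daucan-10-one
Product: 25 2α-acetoxy-6α-(3,4-dimethoxybenzoyloxy)-8β,9α-epoxy-5αH-daucane-4β,10α-diol
Conditions: Zn(BH4)2, Et2O, −30 °C
Reagents that add atoms: none
Why: Chelation-controlled reduction of an α,β-epoxy ketone by Zn(BH4)2: zinc bridges the carbonyl and oxirane oxygens and hydride enters on the side away from C8, here the β face, giving the erythro (10α) alcohol. Both esters are inert to this reagent at −30 °C and the medium stays non-acidic for the oxirane.

## Compound list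

1 | 3-methylphenol | Cc1cccc(O)c1 | starting material
2 | 2-methylpropanoyl chloride | CC(C)C(=O)Cl | starting material
3 | 3-methylphenyl 2-methylpropanoate | Cc1cccc(OC(=O)C(C)C)c1 | intermediate
4 | 1-(2-hydroxy-4-methylphenyl)-2-methylpropan-1-one | Cc1ccc(C(=O)C(C)C)c(O)c1 | intermediate
5 | spirocyclic silicon alkoxide: 4H-1,3,2-benzodioxasiline of 6 whose silicon is held by (R,R)-N,N'-bis(4-bromobenzyl)cyclohexane-1,2-diamine | Cc1ccc2c(c1)O[Si]3(N(Cc4ccc(Br)cc4)[C@@H]4CCCC[C@H]4N3Cc3ccc(Br)cc3)O[C@]2(C(C)C)CC=C | intermediate
6 | 2-[(3S)-3-hydroxy-2-methylhex-5-en-3-yl]-5-methylphenol | Oc1cc(C)ccc1[C@@](O)(C(C)C)CC=C | intermediate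
7 | (4S)-2,2-di-tert-butyl-7-methyl-4-(propan-2-yl)-4-(prop-2-en-1-yl)-4H-1,3,2-benzodioxasiline | Cc1ccc2c(c1)O[Si](C(C)(C)C)(C(C)(C)C)O[C@]2(C(C)C)CC=C | intermediate
8 | [(4S)-2,2-di-tert-butyl-7-methyl-4-(propan-2-yl)-4H-1,3,2-benzodioxasilin-4-yl]acetaldehyde | Cc1ccc2c(c1)O[Si](C(C)(C)C)(C(C)(C)C)O[C@]2(C(C)C)CC=O | intermediate
9 | [(4S)-2,2-di-tert-butyl-7-methyl-4-(propan-2-yl)-4H-1,3,2-benzodioxasilin-4-yl]acetic acid | Cc1ccc2c(c1)O[Si](C(C)(C)C)(C(C)(C)C)O[C@]2(C(C)C)CC(=O)O | intermediate
10 | [(4S)-2,2-di-tert-butyl-7-methyl-4-(propan-2-yl)-4H-1,3,2-benzodioxasilin-4-yl]acetyl chloride | Cc1ccc2c(c1)O[Si](C(C)(C)C)(C(C)(C)C)O[C@]2(C(C)C)CC(=O)Cl | intermediate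
11 | 3-diazo-1-[(4S)-2,2-di-tert-butyl-7-methyl-4-(propan-2-yl)-4H-1,3,2-benzodioxasilin-4-yl]butan-2-one | Cc1ccc2c(c1)O[Si](C(C)(C)C)(C(C)(C)C)O[C@]2(C(C)C)CC(=O)C(C)=[N+]=[N-] | intermediate
12 | norcaradiene valence isomer of 13 (cyclopropane C1–C5–C10 cis-fused to ring A and to the cyclohexadiene, C1 methyl over the diene) | O4C1=CC(C)=C[C@H]2[C@]3(C)C(=O)C[C@](O[Si]4(C(C)(C)C)C(C)(C)C)(C(C)C)[C@]123 | intermediate
13 | (1S,4S)-4,6-[(di-tert-butylsilanediyl)bis(oxy)]dauca-5,7,9-trien-2-one (C1 methyl β; C4 oxygen β, isopropyl α) | O1C2=C3[C@@](O[Si]1(C(C)(C)C)C(C)(C)C)(C(C)C)CC(=O)[C@@]3(C)C=CC(C)=C2 | intermediate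
14 | 4β-hydroxy-5αH-dauca-7,9-diene-2,6-dione | O=C1C=C(C)C=C[C@]2(C)C(=O)C[C@](O)(C(C)C)[C@@H]12 | intermediate
15 | 2α,4β-dihydroxy-5αH-dauca-7,9-dien-6-one | O=C1C=C(C)C=C[C@]2(C)[C@H](O)C[C@](O)(C(C)C)[C@@H]12 | intermediate
16 | 2α-acetoxy-4β-hydroxy-5αH-dauca-7,9-dien-6-one | O=C1C=C(C)C=C[C@]2(C)[C@H](OC(C)=O)C[C@](O)(C(C)C)[C@@H]12 | intermediate
17 | 2α-acetoxy-9α,10α-epoxy-4β-hydroxy-5αH-dauc-7-en-6-one | O=C1C=C(C)[C@@H]3O[C@@H]3[C@]2(C)[C@H](OC(C)=O)C[C@](O)(C(C)C)[C@@H]12 | intermediate
18 | 2α-acetoxy-4β,10α-dihydroxy-5αH-dauc-8-en-6-one | O=C1CC(C)=C[C@H](O)[C@]2(C)[C@H](OC(C)=O)C[C@](O)(C(C)C)[C@@H]12 | intermediate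
19 | 2α-acetoxy-5αH-dauc-8-ene-4β,6α,10α-triol | O[C@@H]1CC(C)=C[C@H](O)[C@]2(C)[C@H](OC(C)=O)C[C@](O)(C(C)C)[C@@H]12 | intermediate
20 | 2α-acetoxy-4β,6α-dihydroxy-5αH-dauc-8-en-10-one | O[C@@H]1CC(C)=CC(=O)[C@]2(C)[C@H](OC(C)=O)C[C@](O)(C(C)C)[C@@H]12 | intermediate
21 | 3,4-dimethoxybenzoyl chloride | COc1ccc(C(=O)Cl)cc1OC | starting material
22 | 2α-acetoxy-6α-(3,4-dimethoxybenzoyloxy)-4β-hydroxy-5αH-dauc-8-en-10-one | COc1ccc(C(=O)O[C@@H]2CC(C)=CC(=O)[C@]3(C)[C@H](OC(C)=O)C[C@](O)(C(C)C)[C@@H]23)cc1OC | intermediate
23 | (8E)-isomer of 22 (twisted enone; C7 displaced to the β face, C10 to the α face) | COc1ccc(C(=O)O[C@@H]2C/C(C)=C/C(=O)[C@]3(C)[C@H](OC(C)=O)C[C@](O)(C(C)C)[C@@H]23)cc1OC | intermediate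
24 | 2α-acetoxy-6α-(3,4-dimethoxybenzoyloxy)-8β,9α-epoxy-4β-hydroxy-5αH-daucan-10-one (oxirane trans-fused; C8 methyl α, H-9 β) | COc1ccc(C(=O)O[C@@H]2C[C@@]3(C)O[C@@H]3C(=O)[C@]3(C)[C@H](OC(C)=O)C[C@](O)(C(C)C)[C@@H]23)cc1OC | intermediate
25 | 2α-acetoxy-6α-(3,4-dimethoxybenzoyloxy)-8β,9α-epoxy-5αH-daucane-4β,10α-diol (CNP0197096.2) | COc1ccc(C(=O)O[C@@H]2C[C@@]3(C)O[C@@H]3[C@H](O)[C@]3(C)[C@H](OC(C)=O)C[C@](O)(C(C)C)[C@@H]23)cc1OC | target

## Step count and risks

Total: 16 steps. Longest linear sequence: 16 steps (1 → 25); 2, 21 and the allylsilane of step 2 are purchased.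

**Step 15 (Proposed new method).**
- What may go wrong: the (E)-enone may return to the Z form, dimerise or add the C4 hydroxyl across C8 faster than it accepts oxygen. The photoisomerisation may populate the other twist isomer, which would give the 8α,9β-oxirane; the sense is fixed by how the bridge C7–C6–C5–C1–C10 folds and cannot be predicted by inspection. The strained oxirane may also open once formed.
- Fallback: a twisted alkene is kept, because no ground-state reaction can fuse an oxirane trans onto a closed seven-membered ring, but the transient enone is replaced by a persistent (E)-cycloalkene. Two reaction types that are each described for medium rings are used: silver-trapped sensitised photoisomerisation of cycloheptenes, and dioxirane or peracid epoxidation of isolated trans-cycloalkenes with retention.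
- The fallback leaves the route at 19. Acylation with 21 (DMAP, Et3N, −20 °C) at the less hindered C6 hydroxyl gives 2α-acetoxy-6α-(3,4-dimethoxybenzoyloxy)-5αH-dauc-8-ene-4β,10α-diol F1. Singlet-sensitised Z→E photoisomerisation (methyl benzoate, 254 nm, flow, continuous capture of the E isomer on AgNO3-loaded silica) gives the AgNO3 complex of the (8E)-alkene F2. Release of the alkene with aqueous NaCl at −20 °C in the presence of DMDO gives 25, where the fallback rejoins the route.
- C10 keeps the α-hydroxyl set in steps 10 and 11, so steps 13, 15 and 16 are not needed. If this also fails, the oxirane can only be put in place before ring B is closed, which is the logic of the first alternative.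

**Step 6 (key step).**
- What may go wrong: insertion of the carbenoid into the isopropyl methine C–H (a cyclopentanone), carbene dimerisation, or failure of the tether to reach the C5–C10 bond because the bridged substrate is too rigid.
- Fallback: the lock is given up for a freely rotating substrate of the classical type. From 6, O-methylation of the phenol (MeI, K2CO3) gives (3S)-3-(2-methoxy-4-methylphenyl)-2-methylhex-5-en-3-ol F3, and Et3SiOTf with 2,6-lutidine gives its triethylsilyl ether F4. Ozonolysis and chlorite oxidation as in step 4 give (3S)-3-(2-methoxy-4-methylphenyl)-4-methyl-3-(triethylsilyloxy)pentanoic acid F5. Acid chloride formation and diazoethane as in step 5 give (5S)-2-diazo-5-(2-methoxy-4-methylphenyl)-6-methyl-5-(triethylsilyloxy)heptan-3-one F6. Rh2(O2CC3F7)4 gives (3S,8aS)-4-methoxy-6,8a-dimethyl-3-(propan-2-yl)-3-(triethylsilyloxy)-3,8a-dihydroazulen-1(2H)-one F7. Aqueous HF in MeCN hydrolyses the enol ether and removes the silyl group to give 14, where the fallback rejoins the route.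
- Facial control then rests on allylic 1,3-strain (the silyloxy group, not the isopropyl group, lies in the arene plane beside the methoxy group) and site selectivity on sterics. The cost is an acid hydrolysis of the kind the main route avoids.

**Step 2.**
- What may go wrong: enantioselectivity may be insufficient with a ketone that is both branched and ortho-substituted, or the ortho-hydroxybenzylic carbinol may be lost through a quinone methide on work-up.
- Fallback: resolution instead of asymmetric induction. From 4, excess CH2=CHCH2MgBr gives racemic 2-(3-hydroxy-2-methylhex-5-en-3-yl)-5-methylphenol F8. Steps 3 and 4 on the racemate give the racemic silylene F9 and the racemic acid F10. Crystallisation with 1-phenylethylamine (whichever enantiomer makes the wanted salt the less soluble) gives the salt F11 of the (S)-acid, and acidification returns 9, where the fallback rejoins the route.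

**Step 8.**
- What may go wrong: loss of chemoselectivity, with hydride also delivered from the C4 hydroxyl to the dienone carbonyl at C6.
- Fallback: both carbonyls are reduced on purpose and one is restored. From 14, excess Me4NBH(OAc)3 at −20 °C gives 5αH-dauca-7,9-diene-2α,4β,6α-triol F12, and MnO2 re-oxidises only the dienylic C6 alcohol to give 15, where the fallback rejoins the route.

**Step 16.**
- What may go wrong: hydride may arrive from the α face, since the β face of C10 lies beside the angular methyl group and the trans-fused oxirane may not allow the chelate geometry. The zinc Lewis acid may also open or rearrange the oxirane.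
- Fallback: the alkene-based end-game described for step 15 (19 → F1 → F2 → 25) never passes through a C10 ketone, because the 10α-hydroxyl of 19 is carried into the target. It makes no compound beyond F1 and F2.

## Further compounds

F1 | step 15 | 2α-acetoxy-6α-(3,4-dimethoxybenzoyloxy)-5αH-dauc-8-ene-4β,10α-diol | COc1ccc(C(=O)O[C@@H]2CC(C)=C[C@H](O)[C@]3(C)[C@H](OC(C)=O)C[C@](O)(C(C)C)[C@@H]23)cc1OC
F2 | step 15 | AgNO3 complex of the (8E)-isomer of F1 | COc1ccc(C(=O)O[C@@H]2C/C(C)=C/[C@H](O)[C@]3(C)[C@H](OC(C)=O)C[C@](O)(C(C)C)[C@@H]23)cc1OC.[Ag+].[O-][N+](=O)[O-]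
F3 | step 6 | (3S)-3-(2-methoxy-4-methylphenyl)-2-methylhex-5-en-3-ol | COc1cc(C)ccc1[C@@](O)(C(C)C)CC=C
F4 | step 6 | triethylsilyl ether of F3 | COc1cc(C)ccc1[C@@](O[Si](CC)(CC)CC)(C(C)C)CC=C
F5 | step 6 | (3S)-3-(2-methoxy-4-methylphenyl)-4-methyl-3-(triethylsilyloxy)pentanoic acid | COc1cc(C)ccc1[C@@](O[Si](CC)(CC)CC)(C(C)C)CC(=O)O
F6 | step 6 | (5S)-2-diazo-5-(2-methoxy-4-methylphenyl)-6-methyl-5-(triethylsilyloxy)heptan-3-one | COc1cc(C)ccc1[C@@](O[Si](CC)(CC)CC)(C(C)C)CC(=O)C(C)=[N+]=[N-]
F7 | step 6 | (3S,8aS)-4-methoxy-6,8a-dimethyl-3-(propan-2-yl)-3-(triethylsilyloxy)-3,8a-dihydroazulen-1(2H)-one | COC1=C2[C@@](O[Si](CC)(CC)CC)(C(C)C)CC(=O)[C@@]2(C)C=CC(C)=C1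
F8 | step 2 | racemic 2-(3-hydroxy-2-methylhex-5-en-3-yl)-5-methylphenol | Oc1cc(C)ccc1C(O)(C(C)C)CC=C
F9 | step 2 | racemic 2,2-di-tert-butyl-7-methyl-4-(propan-2-yl)-4-(prop-2-en-1-yl)-4H-1,3,2-benzodioxasiline | Cc1ccc2c(c1)O[Si](C(C)(C)C)(C(C)(C)C)OC2(C(C)C)CC=C
F10 | step 2 | racemic [2,2-di-tert-butyl-7-methyl-4-(propan-2-yl)-4H-1,3,2-benzodioxasilin-4-yl]acetic acid | Cc1ccc2c(c1)O[Si](C(C)(C)C)(C(C)(C)C)OC2(C(C)C)CC(=O)O
F11 | step 2 | 1-phenylethylammonium salt of 9 (one amine enantiomer, its stereocentre left unspecified in the SMILES) | Cc1ccc2c(c1)O[Si](C(C)(C)C)(C(C)(C)C)O[C@]2(C(C)C)CC(=O)[O-].CC([NH3+])c1ccccc1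
F12 | step 8 | 5αH-dauca-7,9-diene-2α,4β,6α-triol | O[C@@H]1C=C(C)C=C[C@]2(C)[C@H](O)C[C@](O)(C(C)C)[C@@H]12
F0 | step 16 | none | none
A1 | alternative 1 | epoxy hydroazulenone with C6 hydroxyl, C4 ketone, trans-fused 8,9-oxirane, C10 tert-butyldimethylsilyl ether and C2 triethylsilyl ether | O[C@@H]2C[C@@]3(C)O[C@@H]3[C@H](O[Si](C)(C)C(C)(C)C)[C@]3(C)[C@H](O[Si](CC)(CC)CC)CC(=O)[C@@H]23
A2 | alternative 2 | ring-A aldol with C4 ketone, C1 methyl and 1,3-dithian-2-yl, C2 silyl ether, C5 bearing the C6 carbinol and methallyl arm | C=C(C)C[C@@H](O)[C@@H]1C(=O)C[C@@H](O[Si](C)(C)C(C)(C)C)[C@@]1(C)C2SCCCS2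
A3 | alternative 3 | fully acylated C10 enone with the C8–C9 double bond (same compound as 22) | COc1ccc(C(=O)O[C@@H]2CC(C)=CC(=O)[C@]3(C)[C@H](OC(C)=O)C[C@](O)(C(C)C)[C@@H]23)cc1OC
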